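**Assumptions.** Dimethyl furan-3,4-dicarboxylate, 5-bromo-1,2,3-trimethoxybenzene and 4-bromoveratrole are treated as commercial. The target is assumed to exist as the open γ-hydroxy aryl ketone rather than its cyclic hemiketal, as drawn in the SMILES.

## Retrosynthetic overview
- Magnone B comes from opening the cis-fused γ-lactone **7** with 3,4-dimethoxyphenyllithium. The lactone fixes the 3,4-cis relationship and the exo-aryl (2,3-trans) geometry.
- Lactone **7** comes from acid epimerisation of the endo isomer **6**. **6** comes from regioselective oxidative lactonisation of the all-cis diol **5**, which comes from the all-cis diester **4**.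
- Key step: asymmetric dearomative hydrogenation of the 2-aryl-furan diester **3**, which sets three contiguous stereocentres in one step. **3** comes from C–H arylation of the C2/C5-symmetric furan diester **1**, which breaks its symmetry.
- Ring order: the furan is already present in **1**; the THF ring is formed by dearomatisation (step 2); the lactone ring is formed in step 4 and opened in step 6.

## Route

**Step 1**
Reactants: **1** dimethyl furan-3,4-dicarboxylate (3 equiv); **2** 5-bromo-1,2,3-trimethoxybenzene
Product: **3** dimethyl 2-(3,4,5-trimethoxyphenyl)furan-3,4-dicarboxylate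
Conditions: Pd(OAc)2 (5 mol%), PCy3·HBF4 (10 mol%), PivOH (30 mol%), K2CO3, DMA, 110 °C
Reagents that add atoms: **2**, COc1cc(Br)cc(OC)c1OC (supplies the trimethoxyphenyl group)
Why: Concerted metalation–deprotonation (direct C–H arylation) occurs at the acidic furan α-C–H, and C2/C5 are equivalent, so there is no regiochemistry problem; excess **1** suppresses diarylation.

**Step 2**
Reactant: **3**
Product: **4** dimethyl (2R,3S,4R)-2-(3,4,5-trimethoxyphenyl)oxolane-3,4-dicarboxylate (all-cis)
Conditions: [Ru(cod)(2-methylallyl)2] / chiral NHC (SINpEt-type imidazolinium salt), KOtBu (cat.), H2 (100 bar), hexane/THF, 40 °C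
Reagents that add atoms: none (H2 adds only hydrogen)
Why: Proposed new method: Ru–NHC-catalysed arene hydrogenation delivers H2 syn to one enantioface of the electron-poor furan, making C2, C3 and C4 all cis and setting absolute configuration at C3/C4 (the target's C8/C8'). This is closest to known Ru–NHC asymmetric hydrogenation of furans and benzofurans, extended here to a tetrasubstituted diester. The ligand enantiomer is chosen to give 3S,4R; C2 (R) is inverted in step 5.

**Step 3**
Reactant: **4**
Product: **5** [(2R,3R,4S)-2-(3,4,5-trimethoxyphenyl)oxolane-3,4-diyl]dimethanol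
Conditions: LiAlH4, THF, 0 °C, 1 h; Fieser work-up
Reagents that add atoms: none (hydride only)
Why: Ester reduction only; no stereocentre is touched, and the ethers and aryl methyl ethers survive.

**Step 4**
Reactant: **5**
Product: **6** (3aR,4R,6aR)-4-(3,4,5-trimethoxyphenyl)tetrahydro-1H,3H-furo[3,4-c]furan-1-one (endo-aryl lactone)
Conditions: TEMPO (10 mol%), PhI(OAc)2 (2.4 equiv), CH2Cl2, 25 °C
Reagents that add atoms: none
Why: TEMPO/PIDA oxidative lactonisation of a 1,4-diol: the less hindered C4-CH2OH (remote from the aryl) is oxidised first, and the cis CH2OH traps the aldehyde as a lactol that is oxidised to the cis-fused lactone. The carbonyl therefore ends up on the carbon destined to carry the ketone.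

**Step 5**
Reactant: **6**
Product: **7** (3aR,4S,6aR)-4-(3,4,5-trimethoxyphenyl)tetrahydro-1H,3H-furo[3,4-c]furan-1-one (exo-aryl lactone)
Conditions: TFA/CH2Cl2 (1:4), 25 °C, 6–12 h; then aq. NaHCO3
Reagents that add atoms: none (TFA is a catalyst and is removed)
Why: Acid-mediated benzylic C–O ionisation and reclosure (as in asarinin→sesamin-type furofuran epimerisation) converts the strained endo-aryl bicycle to the thermodynamic exo isomer, which gives the 2,3-trans relationship. The cis ring fusion (C8/C8') is unchanged, and β-lactone formation by translactonisation is impossible.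

**Step 6**
Reactants: **7**; **8** 4-bromo-1,2-dimethoxybenzene (precursor of the aryllithium)
Product: **9** Magnone B, (3,4-dimethoxyphenyl)[(3R,4R,5S)-4-(hydroxymethyl)-5-(3,4,5-trimethoxyphenyl)oxolan-3-yl]methanone
Conditions: **8** + n-BuLi, THF, −78 °C, 30 min; add **7** (1.0 equiv), −78 °C, 1 h; quench at −78 °C with sat. NH4Cl
Reagents that add atoms: 3,4-dimethoxyphenyllithium, COc1ccc([Li])cc1OC
Why: Aryllithium addition to the lactone gives a stable lithium hemiketalate at −78 °C that collapses on work-up to the aryl ketone plus the free CH2OH (lactone-to-ketone opening); no stereocentre changes.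

## Compound list
1 | dimethyl furan-3,4-dicarboxylate | COC(=O)c1cocc1C(=O)OC | starting material
2 | 5-bromo-1,2,3-trimethoxybenzene | COc1cc(Br)cc(OC)c1OC | starting material
3 | dimethyl 2-(3,4,5-trimethoxyphenyl)furan-3,4-dicarboxylate | COC(=O)c1coc(-c2cc(OC)c(OC)c(OC)c2)c1C(=O)OC | intermediate
4 | dimethyl (2R,3S,4R)-2-(3,4,5-trimethoxyphenyl)oxolane-3,4-dicarboxylate | COC(=O)[C@H]1CO[C@@H](c2cc(OC)c(OC)c(OC)c2)[C@H]1C(=O)OC | intermediate
5 | [(2R,3R,4S)-2-(3,4,5-trimethoxyphenyl)oxolane-3,4-diyl]dimethanol | OC[C@H]1CO[C@@H](c2cc(OC)c(OC)c(OC)c2)[C@H]1CO | intermediate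
6 | (3aR,4R,6aR)-4-(3,4,5-trimethoxyphenyl)tetrahydro-1H,3H-furo[3,4-c]furan-1-one | O=C1OC[C@H]2[C@@H]1CO[C@H]2c1cc(OC)c(OC)c(OC)c1 | intermediate
7 | (3aR,4S,6aR)-4-(3,4,5-trimethoxyphenyl)tetrahydro-1H,3H-furo[3,4-c]furan-1-one | O=C1OC[C@H]2[C@@H]1CO[C@@H]2c1cc(OC)c(OC)c(OC)c1 | intermediate
8 | 4-bromo-1,2-dimethoxybenzene | COc1ccc(Br)cc1OC | starting material
9 | Magnone B | COc1ccc(C(=O)[C@H]2CO[C@H](c3cc(OC)c(OC)c(OC)c3)[C@H]2CO)cc1OC | target

Atom check: **3** C17H18O8; **4** C17H22O8; **5** C15H22O6; **6** and **7** C15H18O6; **9** = **7** + C8H10O2 (ArH) = C23H28O8, which matches the target SMILES.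

**Total steps:** 6. **Longest linear sequence:** 6 (from **1**; **2** and **8** are convergent inputs).

**Three steps most likely to fail**
1. **Step 2 (asymmetric furan hydrogenation).** This tetrasubstituted, ester-bearing furan may give low ee or conversion, and it risks benzylic hydrogenolysis or ester α-epimerisation. Fallback: convert **3** to its bis(8-phenylmenthyl) diester (auxiliary of the enantiomeric series that leads to **5**) and hydrogenate over Rh/Al2O3 so the auxiliary directs the all-cis face. Step 3 (LiAlH4) then releases the auxiliary alcohol, which is separated.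
2. **Step 4 (regioselective oxidative lactonisation).** Oxidation of the wrong CH2OH would give the isomeric lactone. Fallback: hydrolyse **4** (Me3SnOH, to avoid epimerisation) to the diacid, close it to the anhydride with Ac2O, then reduce with NaBH4 at the more hindered carbonyl (next to the aryl-bearing carbon) to give **6**.
3. **Step 6 (mono-addition of ArLi).** Over-addition would give the tertiary diaryl carbinol. Fallback: open **7** with Me(MeO)NH·AlMe3 to the hydroxy Weinreb amide, protect as the TBS ether, add the aryl Grignard (from **8**), then remove TBS with TBAF.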